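I took the reading time of 3.0 min as the thing to interpret, because it does not mean the same in flasks of different charge, and the four new flasks share it along with 1.20 equiv of E.

| flask | Z | E | remark | time |
|---|---|---|---|---|
| spring | 3.5 mM | 1.2 equiv | run made earlier |  |
| midnight | 9.9 mM | 1.2 equiv | run made earlier |  |
| summer | 33 mM | 1.2 equiv | run made earlier |  |
| south-west | 4.0 mM | 1.20 equiv |  | 3.0 min |
| south | 8.0 mM | 1.20 equiv |  | 3.0 min |
| west | 15 mM | 1.20 equiv |  | 3.0 min |
| north | 30 mM | 1.20 equiv |  | 3.0 min |

| run | time / s | L / % | Z / % |
|---|---|---|---|
| spring | 12.0 | 0 | 0 |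
| spring | 30.0 | 5.5 | 0 |
| spring | 60.0 | 10.1 | 0 |
| spring | 90.0 | 12.3 | 1.0 |
| spring | 120 | 13.3 | 0.1 |
| midnight | 25.0 | 8.1 | 0 |
| midnight | 50.0 | 16.8 | 0.7 |
| midnight | 80.0 | 20.9 | 0 |
| midnight | 90.0 | 21.6 | 0 |
| midnight | 120 | 23.3 | 0.9 |
| summer | 10.0 | 4.7 | 42.2 |
| summer | 20.0 | 10.0 | 27.8 |
| summer | 40.0 | 19.0 | 7.0 |
| summer | 60.0 | 24.2 | 0 |
| summer | 120 | 25.6 | 0 |

(readings scatter by 1 percentage point)

- the numbers in the tables scatter by 1 percentage point (one standard deviation)
- at the start none of Z is in solution
- a reading or a percentage of L counts all its forms, free or not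
- the concentration of L that is asked is that of its free form alone
- "hardly changes" means that all values lie within two and a half points (for a concentration: within two and a half percent of the largest)

1. [L] (only what is free in solution) at the end for south-west, south, west, north, in this order
2. the shape of the row from first to last (rises all the way / rises, then falls / hardly changes / falls, then rises / falls all the way)

If dissolving is quick and every step after it is a meeting of two dissolved partners, then at a fixed ratio of E to Z the percentages depend on charge times time. So I laid each run on the clock of the midnight run, multiplying its time by its charge and dividing by the midnight charge. South-west's reading falls at 72.7 s, its midnight-equivalent time, and the others follow: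

south: 145 s; west: 273 s; north: 545 s

On this clock (a time normalisation) the curve starts nearly straight, through 8.1% at 25.0 s and 16.8% at 50.0 s, and the spring run's last reading, 13.3% at 42.4 s, falls between them. The knee comes near 80.0 s with 20.9%, and 120 s gives 23.3%. The summer run gives the level, 24.2% at 200 s and 25.6% at 400 s. I did not use it for the rise, since at 133 s, with Z still at 7.0%, it reads 19.0%, less than midnight's 23.3% at an earlier equivalent time.

Interpolating for south-west, taking midnight's last reading for south, the mean of the last two summer readings for west and the last summer reading for north, and counting each reading as free L, which is my assumption, I reckoned: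

south-west: 19.9% of 4.0 mM, so 0.796 mM
south: 1.86 mM; west: 3.73 mM; north: 7.68 mM

The forecast gave 0.6 mM, 1.7 mM, 3.8 mM and 7.6 mM, shape rises all the way, on the ground that “Final yields rise with charge”. Its first point lies below mine.

The flasks gave 0.807 mM, 2.00 mM, 3.96 mM and 7.93 mM, shape rises all the way.

    Z ⇌ J, rate k1*(cs1 - [J]) while solid is left; crystals form when [J] > cs1 (solubility = 16.0 mM, k = 0.200 s⁻¹)
    J + E → L (k = 0.450 M⁻¹ s⁻¹)
    J + L → D (k = 1.10 M⁻¹ s⁻¹)
    Q ⇌ L, rate k4*(cs4 - [L]) while solid is left; crystals form when [L] > cs4 (solubility = 11.0 mM, k = 0.570 s⁻¹)
    2 Z → X (k = 0.420 M⁻¹ s⁻¹)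

In south-west the dissolution of Z had half its turnover behind it at 0.667 s, far sooner than 5.3 min, the half-life of J by the path to L alone with the other concentrations as charged. South at 1.50 min has a midnight-equivalent time of 72.7 s, equal to the 72.7 s of south-west at 3.00 min, and the two flasks stood alike in L, D and J, with L 20.2% against 20.0%, D 15.1% against 14.7% and J 64.6% against 64.7%.

The numbers in the tables were generated by integration with made-up constants; the scatter is artificial.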